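Remark on the chemistry: the given structure carries no descriptor for the C-1–C-1' axis, so the target is taken as the racemic biaryl and no step is asked to control the axis.

Numbering used in the text: biphenyl numbering for the target (C-1 axis carbon, C-2 OH, C-3 acetyl, C-4 OMe, C-5 CH3, C-6 OMe) and ring numbering for the pyranones and pyrylium ions.

## The problem

Contortin is a C2-symmetric 2,2'-biphenol in which both benzene rings are fully substituted: C-1 carries the other ring, C-2 a free hydroxyl, C-3 an acetyl group, C-4 a methoxy, C-5 a methyl and C-6 a methoxy group. There is no sp3 stereocentre; the only stereogenic element is the C-1–C-1' axis, so the task is one of constitution and of bond construction under steric load, not of stereocontrol. The hardest bond is C-1–C-1': it is flanked by four oxygen substituents, and in any arene–arene coupling two electron-rich rings must meet at their most crowded carbon. The second problem is the oxygen pattern: of three oxygens in 1,3,5-relation, only O-2, between the axis and the acetyl group, is free, while O-4, which also flanks the acetyl group, is methylated, so hydrogen bonding to the ketone cannot tell O-2 from O-4 once both are phenols. The rings are phloroglucinol ethers: they are easily oxidized, strong acid can close a dibenzofuran between O-2 and C-6', and boron or aluminium halides cleave the C-4 methyl ether next to the ketone, so the end of the route must be mild. The feature that opens a way around this is that the atoms O(2)–C-2–C-3–C-4(OMe)–C-5(Me)–C-6(O) of each ring are, atom for atom, O-1–C-6–C-5–C-4(OMe)–C-3(Me)–C-2(=O) of a 4-methoxy-3-methyl-2H-pyran-2-one, and the axis carbon C-1 is then the carbon of a 6-methyl group on that heterocycle. Read this way, the biaryl axis is the CH2–CH2 bond of a 1,2-bis(pyranon-6-yl)ethane, the phenolic oxygen is the pyranone ring oxygen, and the C-6 methoxy oxygen is the lactone carbonyl oxygen.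

## Retrosynthesis

The two aryl–acetyl bonds (C-3–CO and C-3'–CO) are cut first, leading from 15 to the biphenol 13. Each ring of 13 has a single unsubstituted carbon, C-3, ortho to the phenol and activated by both methoxy groups, so O-acetylation to 14 and Fries rearrangement need no regiocontrol. Carrying the acetyl group through the ring construction instead would put a methyl ketone, a second carbon acid and electrophile, into the base-mediated key step.

Each benzene ring of 13 is then opened at the C-1–C-6 bond and recognized as a rearranged 2,4-dimethoxy-6-alkylpyrylium ion; both rings together give the bis(pyrylium) salt 10. In the forward direction methoxide should turn 10 into the lactone acetal 11, which opens to the diketone 12 and recloses with loss of methanol. This cut is preferred to a direct C-1–C-1' cut because the axis bond is never made between two arenes. It is preferred to recyclizing the neutral pyranone 9 by lactone methanolysis and Claisen condensation for two reasons: that path delivers O-6 as a phenol, and it passes through a 1,4-diketone with acidic CH2 groups on both outer flanks, which is set up for cyclopentenone formation. In 12 the bridge is the only enolizable position. Precursor 10 has no hindered bond and no phenols to differentiate; the forward step must deliver methoxide to C-2 and close two rings.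

Removing the two O-methyl groups from the former carbonyl oxygens of 10 gives the bis(pyranone) 9. Forward, this is O-alkylation of a vinylogous carbonate with MeOTf.

The CH2–CH2 bond of 9, the future biaryl axis, is cut to two molecules of pyranone 6. The 6-methyl group is the only acidic site of 6; its lithium trienolate 7 is oxidized by iodine to the iodide 8, which alkylates a second molecule of 7. The most hindered bond of the target is thus made as an unhindered sp3–sp3 bond, from a precursor with half the atoms.

Pyranone 6 is the methyl ether of 5, which is cut at the lactone C–O bond and at C-5–C-6 to the β-keto ester 1 and the acetyl donor 2. Forward, γ-acylation of dianion 3 gives the diketo ester 4, which lactonizes. All carbons of the target except the acetyl and O-methyl groups come from 1 and 2.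

## Roads not taken

Alternative 1: Cut C-1–C-1' between two complete arenes and form it by dehydrogenative ortho–ortho coupling of the monomeric ketone A1, 1-(6-hydroxy-2,4-dimethoxy-3-methylphenyl)ethan-1-one, made by acetylating the symmetric phenol A2, 3,5-dimethoxy-4-methylphenol. Equally, A2 could be coupled to 13 and acetylated afterwards. The forward key step is one-electron oxidation (for instance FeCl3 or a peroxide) and coupling at the one free ortho carbon. This is the most obvious road and the shortest by step count. It is not chosen for mechanistic reasons:
- The carbon para to the phenol carries the methyl group, and phenoxyl radicals of para-methyl phenols divert to quinone methides and to ortho–para and C–O linked dimers.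
- In A1 the hydroxyl is hydrogen-bonded to the ketone, which raises its oxidation potential, while the product biphenol is easier to oxidize than the monomer.
- The most crowded bond of the molecule is formed at the stage of maximal crowding.

The chosen plan makes the same bond between two sp3 carbons and never oxidizes an arene.

Alternative 2: The same cut, made reductively. Ullmann homocoupling of the iodide A3, 2-iodo-3,5-dimethoxy-1-(methoxymethoxy)-4-methylbenzene, with copper powder would give the protected biaryl A4, 2,2'-bis(methoxymethoxy)-4,4',6,6'-tetramethoxy-5,5'-dimethyl-1,1'-biphenyl; deprotection then gives 13. The forward key step is copper-mediated coupling of an aryl iodide flanked by two ortho oxygen groups. It avoids oxidation chemistry but needs protection, ortho-iodination, a hot coupling in which reduction of the C–I bond competes, and deprotection. That is four operations from A2 to 13, only one of which builds skeleton, so the step count equals that of the chosen plan while the steric problem is met head-on.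

Alternative 3: Build both rings around a purchased central bond by Claisen chemistry. Tetraethyl ethane-1,1,2,2-tetracarboxylate A5 would serve as a twofold 1,3-dielectrophile and the dianion of hexane-2,4-dione A6 as 1,3-dinucleophile, giving the hexaol A7, 1,1'-(2,2',4,4',6,6'-hexahydroxy-5,5'-dimethyl-[1,1'-biphenyl]-3,3'-diyl)di(ethan-1-one), for selective methylation. The forward key step is four Claisen condensations in one operation. It is not chosen for two reasons. The central C–H groups of A5 are malonate protons, removed at once by the dianion, after which the ester carbons are no longer electrophilic. And A7 has free hydroxyls at C-2 and C-4 on both sides of the acetyl group, which the following methylation cannot tell apart. The chosen plan keeps the idea of an sp3 central bond with ring construction around it, but gives every oxygen a different origin, so no selection among phenols is needed.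

Key step: step 5

## Route

Step 1
Reactants: 1 ethyl 2-methyl-3-oxobutanoate; 2 N-methoxy-N-methylacetamide
Product: 5 4-hydroxy-3,6-dimethyl-2H-pyran-2-one, via dilithium 1-ethoxy-2-methylbuta-1,3-diene-1,3-bis(olate) 3 (not isolated), via ethyl 2-methyl-3,5-dioxohexanoate 4 (not isolated)
Conditions: LiN(i-Pr)2 (2.1 equiv), THF, −78 → 0 °C; 2, −78 → 0 °C; 1 M HCl; crude 4, DBU (1.2 equiv), toluene, reflux; 1 M HCl
Reagents that add atoms: none
Why: γ-Acylation of a β-keto ester dianion by an N-methoxy-N-methyl amide (the chelated tetrahedral adduct prevents over-addition) followed by base-mediated lactonization of the β,δ-diketo ester through its δ-enol, the standard 4-hydroxy-2-pyranone synthesis; the α-stereocentre of 4 disappears on ring formation.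

Step 2
Reactants: 5 4-hydroxy-3,6-dimethyl-2H-pyran-2-one
Product: 6 4-methoxy-3,6-dimethyl-2H-pyran-2-one
Conditions: Me2SO4 (1.2 equiv), K2CO3, acetone, reflux
Reagents that add atoms: dimethyl sulfate, COS(=O)(=O)OC
Why: O-Methylation of the vinylogous acid under Williamson conditions should give the 4-methoxy-2-pyranone as the main product; C-3 is already substituted, so C-methylation is not expected to compete, and the isomeric 2-methoxy-4-pyranone would be a separable minor product.

Step 3
Reactants: 6 4-methoxy-3,6-dimethyl-2H-pyran-2-one (two molecules)
Product: 9 6,6'-(ethane-1,2-diyl)bis(4-methoxy-3-methyl-2H-pyran-2-one), via lithium 4-methoxy-3-methyl-6-methylidene-6H-pyran-2-olate 7 (not isolated), via 6-(iodomethyl)-4-methoxy-3-methyl-2H-pyran-2-one 8 (not isolated)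
Conditions: LiN(i-Pr)2 (1.05 equiv), THF, −78 °C; I2 (0.5 equiv) in THF added slowly, −78 → 0 °C
Reagents that add atoms: none
Why: Oxidative enolate dimerization: the 6-methyl group is the only acidic site of 6 (vinylogous to the lactone carbonyl), iodine converts half of trienolate 7 into the allylic-type iodide 8, and the remaining 7 is alkylated by 8 at its exocyclic carbon, as with ester enolates and picolyl anions.

Step 4
Reactants: 9 6,6'-(ethane-1,2-diyl)bis(4-methoxy-3-methyl-2H-pyran-2-one)
Product: 10 6,6'-(ethane-1,2-diyl)bis(2,4-dimethoxy-3-methylpyrylium) bis(trifluoromethanesulfonate)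
Conditions: MeOTf (3 equiv), CH2Cl2, 23 → 40 °C, argon; precipitation with dry Et2O
Reagents that add atoms: methyl trifluoromethanesulfonate, COS(=O)(=O)C(F)(F)F
Why: O-Alkylation of a lactone carbonyl to an alkoxypyrylium salt: the carbonyl oxygen of a 4-methoxy-2-pyranone is the nucleophilic site (vinylogous carbonate) and methylation gives an aromatic 2,4-dimethoxypyrylium ion, kept intact by the non-nucleophilic triflate.

Step 5
Reactants: 10 6,6'-(ethane-1,2-diyl)bis(2,4-dimethoxy-3-methylpyrylium) bis(trifluoromethanesulfonate)
Product: 13 4,4',6,6'-tetramethoxy-5,5'-dimethyl-[1,1'-biphenyl]-2,2'-diol, via 6,6'-(ethane-1,2-diyl)bis(2,2,4-trimethoxy-3-methyl-2H-pyran) 11 (not isolated), via (3E,9E)-1,1,3,10,12,12-hexamethoxy-2,11-dimethyldodeca-1,3,9,11-tetraene-5,8-dione 12 (not isolated)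
Conditions: 10 added to NaOMe (6 equiv), MeOH–THF, −40 → 23 °C, then 65 °C; aq. NH4Cl
Reagents that add atoms: sodium methoxide, [Na+].[O-]C (after addition at C-2 the two geminal methoxy groups are equivalent, so part of the 6-methoxy groups of 13 stem from it)
Why: Proposed new method: a 2-alkoxypyrylium ion is turned into a phenol by alkoxide addition, ring opening and ring closure through the carbon of its 6-alkyl group; the closest known reaction types are the base-induced recyclization of 2-methylpyrylium salts to phenols and the formation of lactone acetals from O-alkylated lactones and alkoxides. Methoxide, a hard nucleophile, should add under charge control at C-2, the only ring carbon bound to two oxygens, giving the lactone acetal 11 (addition at C-4 is reversible and cannot open the ring; C-6 is shielded by its alkyl group). As a 2H-pyran, 11 opens by 6π electrocyclic ring opening to the keto ketene acetal 12, whose ketone oxygen is the former ring oxygen and whose central C=C keeps the cis geometry of the ring. Methoxide enolizes each ketone toward the bridge CH2, the only enolizable position in 12, and the 2-oxidohexatriene closes in a thermal disrotatory 6π electrocyclization (equally a six-membered addition of the enolate carbon to the δ-carbon of the push-pull dienone), which forms the C-1–C-6 bond of each benzene ring. Loss of methoxide from the C(OMe)2 carbon and enolization give the phenoxide; this aromatization is irreversible and should pull both halves through. No stereocentre is created and the biaryl axis forms as the racemate. The selectivity needed is constitutional, namely which oxygen ends as the free phenol and where the axis carbon sits, and the substrate fixes both: the pyran ring oxygen must become O-2, the two methylated oxygens stay as the 4- and 6-methoxy groups, and the bridge carbon can only become C-1 between them. Aldol diversion of the 1,4-diketone 12 is not possible, since an enolate at a bridge carbon can reach the other carbonyl only through a three-membered ring.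

Step 6
Reactants: 13 4,4',6,6'-tetramethoxy-5,5'-dimethyl-[1,1'-biphenyl]-2,2'-diol
Product: 15 contortin, 1,1'-(2,2'-dihydroxy-4,4',6,6'-tetramethoxy-5,5'-dimethyl-[1,1'-biphenyl]-3,3'-diyl)di(ethan-1-one), via 4,4',6,6'-tetramethoxy-5,5'-dimethyl-[1,1'-biphenyl]-2,2'-diyl diacetate 14 (not isolated)
Conditions: Ac2O (2.2 equiv), Sc(OTf)3 (20 mol %), MeNO2–toluene, 23 °C, then 80 °C
Reagents that add atoms: acetic anhydride, CC(=O)OC(C)=O
Why: O-Acetylation followed by Lewis-acid-catalysed Fries rearrangement; each ring has one unsubstituted carbon (C-3), ortho to the phenol and activated by both methoxy groups, so the acyl group can only arrive there, and the product is held as the hydrogen-bonded ortho-hydroxy ketone.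

## Compound list

1 | ethyl 2-methyl-3-oxobutanoate | CCOC(=O)C(C)C(C)=O | starting material
2 | N-methoxy-N-methylacetamide | CC(=O)N(C)OC | starting material
3 | dilithium 1-ethoxy-2-methylbuta-1,3-diene-1,3-bis(olate) | [Li+].[Li+].CCOC([O-])=C(C)C([O-])=C | intermediate
4 | ethyl 2-methyl-3,5-dioxohexanoate (racemic) | CCOC(=O)C(C)C(=O)CC(C)=O | intermediate
5 | 4-hydroxy-3,6-dimethyl-2H-pyran-2-one | CC1=CC(O)=C(C)C(=O)O1 | intermediate
6 | 4-methoxy-3,6-dimethyl-2H-pyran-2-one | COC1=C(C)C(=O)OC(C)=C1 | intermediate
7 | lithium 4-methoxy-3-methyl-6-methylidene-6H-pyran-2-olate | [Li+].[O-]C1=C(C)C(OC)=CC(=C)O1 | intermediate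
8 | 6-(iodomethyl)-4-methoxy-3-methyl-2H-pyran-2-one | COC1=C(C)C(=O)OC(CI)=C1 | intermediate
9 | 6,6'-(ethane-1,2-diyl)bis(4-methoxy-3-methyl-2H-pyran-2-one) | COC1=C(C)C(=O)OC(CCC2=CC(OC)=C(C)C(=O)O2)=C1 | intermediate
10 | 6,6'-(ethane-1,2-diyl)bis(2,4-dimethoxy-3-methylpyrylium) bis(trifluoromethanesulfonate) | COc1cc(CCc2cc(OC)c(C)c(OC)[o+]2)[o+]c(OC)c1C.[O-]S(=O)(=O)C(F)(F)F.[O-]S(=O)(=O)C(F)(F)F | intermediate
11 | 6,6'-(ethane-1,2-diyl)bis(2,2,4-trimethoxy-3-methyl-2H-pyran) | COC1=C(C)C(OC)(OC)OC(CCC2=CC(OC)=C(C)C(OC)(OC)O2)=C1 | intermediate
12 | (3E,9E)-1,1,3,10,12,12-hexamethoxy-2,11-dimethyldodeca-1,3,9,11-tetraene-5,8-dione | COC(OC)=C(C)/C(OC)=C\C(=O)CCC(=O)/C=C(OC)\C(C)=C(OC)OC | intermediate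
13 | 4,4',6,6'-tetramethoxy-5,5'-dimethyl-[1,1'-biphenyl]-2,2'-diol | COc1cc(O)c(-c2c(O)cc(OC)c(C)c2OC)c(OC)c1C | intermediate
14 | 4,4',6,6'-tetramethoxy-5,5'-dimethyl-[1,1'-biphenyl]-2,2'-diyl diacetate | COc1cc(OC(C)=O)c(-c2c(OC(C)=O)cc(OC)c(C)c2OC)c(OC)c1C | intermediate
15 | contortin, 1,1'-(2,2'-dihydroxy-4,4',6,6'-tetramethoxy-5,5'-dimethyl-[1,1'-biphenyl]-3,3'-diyl)di(ethan-1-one), racemic about the axis | COc1c(C)c(OC)c(-c2c(O)c(C(C)=O)c(OC)c(C)c2OC)c(O)c1C(C)=O | target

Total step count: 6. Longest linear sequence: 6 steps.

## Least certain steps

Step 5 (key step, proposed new method). What may go wrong: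
- Methoxide may add at the alkyl-bearing C-6 of the pyrylium ring, which after ring opening gives a dienoate ester that does not close under these conditions.
- Methoxide may attack an O-methyl group by SN2, which returns 9.
- Enolization of 12 may be slow, so that the second ring closure, which builds the crowded axis environment, stalls at the half-cyclized stage.

The fallback uses known chemistry, sets out from 9 and comes back at 15. Heating 9 with NaOMe in MeOH in a sealed vessel at about 180 °C (lactone methanolysis and intramolecular Claisen condensation, the known way from 4-methoxy-6-alkyl-2-pyranones to 5-methoxyresorcinols) should give 4,4'-dimethoxy-5,5'-dimethyl-[1,1'-biphenyl]-2,2',6,6'-tetraol F1. C-Acetylation at the single free position of each ring (Ac2O with a Lewis acid, then K2CO3/MeOH to free any esterified phenol) should give 1,1'-(2,2',6,6'-tetrahydroxy-4,4'-dimethoxy-5,5'-dimethyl-[1,1'-biphenyl]-3,3'-diyl)di(ethan-1-one) F2. Me2SO4 (2 equiv) with K2CO3 in acetone should then methylate the 6- and 6'-hydroxyls, which are para to the ketone and not hydrogen-bonded, and leave the chelated 2-hydroxyls, giving 15. Here the 4-methoxy group is fixed by construction, so chelation has only one ortho hydroxyl to protect.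

Step 3. What may go wrong: proton transfer between trienolate 7 and iodide 8 with further oxidation to the alkene, iodination at ring carbon C-5 instead of the exocyclic carbon, or conjugate self-addition of 7 to unlithiated 6. The fallback takes the central bond from succinic acid instead of making it, sets out from 1 (as its dianion 3) and comes back at 9. Two equivalents of 3 are acylated with N1,N4-dimethoxy-N1,N4-dimethylbutanediamide F3 (from succinyl chloride and N,O-dimethylhydroxylamine) to give diethyl 2,11-dimethyl-3,5,8,10-tetraoxododecanedioate F4. DBU in hot toluene closes both lactones to 6,6'-(ethane-1,2-diyl)bis(4-hydroxy-3-methyl-2H-pyran-2-one) F5, and Me2SO4/K2CO3 gives 9.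

Step 4. What may go wrong: incomplete methylation of the second ring when the monocation precipitates, or hydrolysis of the salt by traces of water back to 9. The fallback activates the lactone through sulfur, sets out from 9 and comes back at 13. Thionation with P4S10 should give 6,6'-(ethane-1,2-diyl)bis(4-methoxy-3-methyl-2H-pyran-2-thione) F6, whose thiocarbonyl sulfur is alkylated by MeI alone to 6,6'-(ethane-1,2-diyl)bis[4-methoxy-3-methyl-2-(methylsulfanyl)pyrylium] diiodide F7. Under the conditions of step 5, methoxide adds at C-2 and methanethiolate, the better leaving group, is lost either before ring opening or in the aromatization, giving 13.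

Step 6. What may go wrong: acid-induced closure of a dibenzofuran by attack of O-2 on C-6' with loss of methanol, intermolecular acyl transfer that stops at phenol or monoketone, or cleavage of the C-4 methyl ether next to the new ketone. The fallback sets out from 13 and comes back at 15. Diacetate 14 is prepared and isolated (Ac2O, pyridine) and irradiated at 254 nm in methanol (photo-Fries rearrangement, a neutral radical-pair process); with the para and the other ortho position blocked, the acetyl radical can recombine only at C-3, giving 15.

## Further compounds

F1 | step 5 | 4,4'-dimethoxy-5,5'-dimethyl-[1,1'-biphenyl]-2,2',6,6'-tetraol | COc1cc(O)c(-c2c(O)cc(OC)c(C)c2O)c(O)c1C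
F2 | step 5 | 1,1'-(2,2',6,6'-tetrahydroxy-4,4'-dimethoxy-5,5'-dimethyl-[1,1'-biphenyl]-3,3'-diyl)di(ethan-1-one) | COc1c(C(C)=O)c(O)c(-c2c(O)c(C(C)=O)c(OC)c(C)c2O)c(O)c1C
F3 | step 3 | N1,N4-dimethoxy-N1,N4-dimethylbutanediamide | CON(C)C(=O)CCC(=O)N(C)OC
F4 | step 3 | diethyl 2,11-dimethyl-3,5,8,10-tetraoxododecanedioate | CCOC(=O)C(C)C(=O)CC(=O)CCC(=O)CC(=O)C(C)C(=O)OCC
F5 | step 3 | 6,6'-(ethane-1,2-diyl)bis(4-hydroxy-3-methyl-2H-pyran-2-one) | CC1=C(O)C=C(CCC2=CC(O)=C(C)C(=O)O2)OC1=O
F6 | step 4 | 6,6'-(ethane-1,2-diyl)bis(4-methoxy-3-methyl-2H-pyran-2-thione) | COC1=C(C)C(=S)OC(CCC2=CC(OC)=C(C)C(=S)O2)=C1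
F7 | step 4 | 6,6'-(ethane-1,2-diyl)bis[4-methoxy-3-methyl-2-(methylsulfanyl)pyrylium] diiodide | COc1cc(CCc2cc(OC)c(C)c(SC)[o+]2)[o+]c(SC)c1C.[I-].[I-]
F0 | step 6 | none | none
A1 | alternative 1 | 1-(6-hydroxy-2,4-dimethoxy-3-methylphenyl)ethan-1-one | COc1cc(O)c(C(C)=O)c(OC)c1C
A2 | alternative 1 | 3,5-dimethoxy-4-methylphenol | COc1cc(O)cc(OC)c1C
A3 | alternative 2 | 2-iodo-3,5-dimethoxy-1-(methoxymethoxy)-4-methylbenzene | COCOc1cc(OC)c(C)c(OC)c1I
A4 | alternative 2 | 2,2'-bis(methoxymethoxy)-4,4',6,6'-tetramethoxy-5,5'-dimethyl-1,1'-biphenyl | COCOc1cc(OC)c(C)c(OC)c1-c1c(OCOC)cc(OC)c(C)c1OC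
A5 | alternative 3 | tetraethyl ethane-1,1,2,2-tetracarboxylate | CCOC(=O)C(C(=O)OCC)C(C(=O)OCC)C(=O)OCC
A6 | alternative 3 | hexane-2,4-dione | CCC(=O)CC(C)=O
A7 | alternative 3 | 1,1'-(2,2',4,4',6,6'-hexahydroxy-5,5'-dimethyl-[1,1'-biphenyl]-3,3'-diyl)di(ethan-1-one) | CC(=O)c1c(O)c(C)c(O)c(-c2c(O)c(C)c(O)c(C(C)=O)c2O)c1O
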